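**Retrosynthetic overview**

1. The target is a cis-fused 3-bromodrimane. In ring B the exocyclic olefin C12=C8 sits next to the C9 methine that carries the benzylic C11H2–aryl group, and this array (1,1-disubstituted olefin, adjacent methine, benzylic CH2) is the retron of a hydride-terminated enyne cyclization.
2. Ring B is therefore closed at C8–C9 from a C8≡C12 alkyne and a C9=C11 styrene by palladium hydride catalysis. This one operation creates the exocyclic methylene, the C9 stereocentre and the benzylic CH2.
3. The enyne comes from a dialdehyde (Ohira–Bestmann at the unhindered formyl group, then boron–Wittig and Suzuki–Miyaura coupling with a 4-bromo-2,5-bis(silyloxy)benzaldehyde at the quaternary one).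
4. The dialdehyde comes from ozonolysis of a temporary cyclohexene. That ring and ring A (C3–Br, C4 gem-dimethyl, cis C5 and C10 arms) are made together by an enantioselective bromonium cyclization of a nerol-derived (Z,Z)-trienyl silane.
5. Order of ring formation: ring A plus temporary carbocycle (step 4), carbocycle opened (step 5), ring B (step 11), deprotection (step 12).

Key step: step 11

Remark: the target is taken as drawn, i.e. the cis-fused isomer (H5 and the C10 methyl cis; 3S,5S,9R,10R in the drimane numbering used throughout), and the catalyst enantiomer that gives the (3S) bromide in step 4 is assumed to be found by screening both antipodes.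

Step 1
Reactants: 1 nerol
Product: 2 neryl bromide, (2Z)-1-bromo-3,7-dimethylocta-2,6-diene
Conditions: PBr3, Et2O, −10 °C
Reagents that add atoms: phosphorus tribromide, BrP(Br)Br
Why: Allylic alcohol to allylic bromide through the phosphite ester (SN2) at low temperature, which should keep the Z olefin; no stereocentre is formed.

Step 2
Reactants: 2 neryl bromide; 3 1-(trimethylsilyl)propyne
Product: 5 trimethyl[(5Z)-6,10-dimethylundeca-5,9-dien-1-yn-1-yl]silane, via silylpropargyllithium 4 (not isolated)
Conditions: n-BuLi, TMEDA, THF, −78 °C; then 2, −78 °C to rt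
Reagents that add atoms: none
Why: Propargylic lithiation of 3 and SN2 alkylation of the primary allylic bromide (1,5-enyne synthesis by propargyl anion alkylation), the silyl group steering attack to the propargylic carbon.

Step 3
Reactants: 5 trimethyl[(5Z)-6,10-dimethylundeca-5,9-dien-1-yn-1-yl]silane
Product: 7 trimethyl[(1Z,5Z)-6,10-dimethylundeca-1,5,9-trien-1-yl]silane, via alkenylalane 6 (not isolated)
Conditions: i-Bu2AlH, N-methylpyrrolidine, heptane, 60 °C; then dilute HCl, 0 °C
Reagents that add atoms: none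
Why: cis-Hydroalumination of a silylalkyne in the presence of a tertiary amine puts aluminium on the silyl-bearing carbon, so protonolysis should give the (Z)-vinylsilane while the trisubstituted olefins stay untouched.

Step 4
Reactants: 7 trimethyl[(1Z,5Z)-6,10-dimethylundeca-1,5,9-trien-1-yl]silane
Product: 8 (4aS,6S,8aR)-6-bromo-5,5,8a-trimethyl-3,4,4a,5,6,7,8,8a-octahydronaphthalene (cis-fused)
Conditions: chiral BINOL-derived thiophosphoramide Lewis base (10 mol %), DBDMH (0.55 equiv), toluene–CH2Cl2, −90 °C
Reagents that add atoms: 1,3-dibromo-5,5-dimethylhydantoin, CC1(C)N(Br)C(=O)N(Br)C1=O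
Why: Proposed new method: the catalyst-bound bromonium donor should transfer Br+ to the most electron-rich terminal olefin, the (Z)-C5=C10 olefin attacks through a chair (Br equatorial, C6 axial), and the tertiary C10 cation is captured anti by the ipso carbon of the (Z)-vinylsilane (6-endo) with loss of the silyl group to leave the C8=C9 olefin; anti addition across the Z olefin sets the cis ring fusion and the C3/C5/C10 relative configuration and the catalyst sets the absolute one; the closest known reactions are catalytic enantioselective bromonium polyene cyclizations with arene terminators and vinylsilane-terminated cationic cyclizations of (Z)-4-silylbut-3-enyl chains.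

Step 5
Reactants: 8 (4aS,6S,8aR)-6-bromo-5,5,8a-trimethyl-3,4,4a,5,6,7,8,8a-octahydronaphthalene
Product: 10 (1S,2S,4S)-4-bromo-1,3,3-trimethyl-2-(3-oxopropyl)cyclohexane-1-carbaldehyde, via secondary ozonide 9 (not isolated)
Conditions: O3, CH2Cl2, −78 °C; then PPh3, −78 °C to rt
Reagents that add atoms: ozone, [O-][O+]=O
Why: Ozonolysis of the only olefin with reductive work-up opens the temporary ring to the two cis formyl arms without touching a stereocentre (the quaternary aldehyde cannot epimerise).

Step 6
Reactants: 10 (1S,2S,4S)-4-bromo-1,3,3-trimethyl-2-(3-oxopropyl)cyclohexane-1-carbaldehyde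
Product: 11 (1S,2S,4S)-4-bromo-2-(but-3-yn-1-yl)-1,3,3-trimethylcyclohexane-1-carbaldehyde
Conditions: dimethyl (1-diazo-2-oxopropyl)phosphonate, K2CO3, MeOH, 0 °C
Reagents that add atoms: dimethyl (1-diazo-2-oxopropyl)phosphonate, COP(=O)(OC)C(=[N+]=[N-])C(C)=O
Why: Ohira–Bestmann homologation should occur only at the unhindered CH2–CHO group, the formyl group on the quaternary carbon being neopentyl-shielded and much slower.

Step 7
Reactants: 11 (1S,2S,4S)-4-bromo-2-(but-3-yn-1-yl)-1,3,3-trimethylcyclohexane-1-carbaldehyde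
Product: 12 2-{(E)-2-[(1R,2S,4S)-4-bromo-2-(but-3-yn-1-yl)-1,3,3-trimethylcyclohexyl]ethenyl}-4,4,5,5-tetramethyl-1,3,2-dioxaborolane
Conditions: CH2(Bpin)2, lithium 2,2,6,6-tetramethylpiperidide (from n-BuLi and the amine), THF, 0 °C; then 11, −78 °C to rt
Reagents that add atoms: bis(4,4,5,5-tetramethyl-1,3,2-dioxaborolan-2-yl)methane, C(B1OC(C)(C)C(C)(C)O1)B1OC(C)(C)C(C)(C)O1
Why: Boron–Wittig olefination, in which the lithiated geminal bis(boronate) adds to the hindered aldehyde and eliminates a borate to give the (E)-alkenyl boronate, the alkyl bromide and alkyne being inert to this stabilised carbanion.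

Step 8
Reactants: 13 4-bromo-2,5-dimethoxybenzaldehyde
Product: 14 4-bromo-2,5-dihydroxybenzaldehyde
Conditions: BBr3, CH2Cl2, −78 °C to rt; then H2O
Reagents that add atoms: none
Why: Lewis-acid demethylation of aryl methyl ethers by BBr3, tolerated by the aryl bromide and the aldehyde.

Step 9
Reactants: 14 4-bromo-2,5-dihydroxybenzaldehyde
Product: 15 4-bromo-2,5-bis[(triisopropylsilyl)oxy]benzaldehyde
Conditions: i-Pr3SiOTf, 2,6-lutidine, CH2Cl2, 0 °C
Reagents that add atoms: triisopropylsilyl trifluoromethanesulfonate, CC(C)[Si](OS(=O)(=O)C(F)(F)F)(C(C)C)C(C)C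
Why: Silylation of both phenols with the silyl triflate, the bulky triisopropylsilyl ethers being chosen to survive aqueous base and formic acid in the next two steps.

Step 10
Reactants: 12 2-{(E)-2-[(1R,2S,4S)-4-bromo-2-(but-3-yn-1-yl)-1,3,3-trimethylcyclohexyl]ethenyl}-4,4,5,5-tetramethyl-1,3,2-dioxaborolane; 15 4-bromo-2,5-bis[(triisopropylsilyl)oxy]benzaldehyde
Product: 16 4-{(E)-2-[(1R,2S,4S)-4-bromo-2-(but-3-yn-1-yl)-1,3,3-trimethylcyclohexyl]ethenyl}-2,5-bis[(triisopropylsilyl)oxy]benzaldehyde
Conditions: Pd(dppf)Cl2 (5 mol %), K3PO4, THF–H2O, 50 °C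
Reagents that add atoms: none
Why: Suzuki–Miyaura coupling of the (E)-alkenyl boronate with the aryl bromide activated by its para formyl group, with retention of olefin geometry and without insertion of palladium into the hindered secondary alkyl bromide.

Step 11
Reactants: 16 4-{(E)-2-[(1R,2S,4S)-4-bromo-2-(but-3-yn-1-yl)-1,3,3-trimethylcyclohexyl]ethenyl}-2,5-bis[(triisopropylsilyl)oxy]benzaldehyde
Product: 17 4-{[(1R,4aS,6S,8aR)-6-bromo-5,5,8a-trimethyl-2-methylidenedecahydronaphthalen-1-yl]methyl}-2,5-bis[(triisopropylsilyl)oxy]benzaldehyde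
Conditions: Pd2(dba)3·CHCl3 (2.5 mol %), P(o-tol)3 (10 mol %), HCO2H (2 equiv), 1,4-dioxane, 60 °C
Reagents that add atoms: none
Why: Oxidative addition of formic acid to zerovalent palladium gives a palladium hydride formate that adds across the terminal alkyne with palladium on internal C8; the C8 alkenylpalladium inserts the styrene by 6-exo-trig carbopalladation (C8–C9 bond, ring B), which places palladium on benzylic C11, and loss of CO2 followed by C–H reductive elimination gives the CH2–aryl group and returns zerovalent palladium. The closest known reaction type is the palladium-catalysed hydride-terminated cycloisomerization of 1,6- and 1,7-enynes with formic acid or with a silane and acetic acid. The new C9 stereocentre is controlled by ring A: in the chair-like transition state ring B forms from the axial C5 arm and the equatorial C10 arm, C4 stays equatorial to the new ring and the styrene terminus C11 is pseudo-equatorial, which should put H9 cis to H5 and to the C10 methyl (9R); this is also the more stable epimer, because the other one has C11 axial or forces the gem-dimethyl carbon axial on ring B. The step needs exo over endo closure and hydride capture faster than beta-hydride elimination; the three-atom tether and formation of a benzyl-stabilised (eta-3) palladium species favour the 6-exo mode, and the same stabilisation slows beta-hydride loss so that formate decarboxylation can intervene. The hindered secondary bromide, the silyl ethers and the aryl aldehyde should be inert to palladium hydride under these near-neutral conditions, and any Z styrene would converge on the same product because C11 ends as CH2.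

Step 12
Reactants: 17 4-{[(1R,4aS,6S,8aR)-6-bromo-5,5,8a-trimethyl-2-methylidenedecahydronaphthalen-1-yl]methyl}-2,5-bis[(triisopropylsilyl)oxy]benzaldehyde
Product: 18 4-{[(1R,4aS,6S,8aR)-6-bromo-5,5,8a-trimethyl-2-methylidenedecahydronaphthalen-1-yl]methyl}-2,5-dihydroxybenzaldehyde
Conditions: Bu4NF, AcOH, THF, 0 °C
Reagents that add atoms: none
Why: Fluoride cleaves both aryl silyl ethers with acetic acid buffering the phenoxides, conditions that should leave the exocyclic olefin, the bromide and the aldehyde untouched.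

**Compound list**

1 | nerol, (2Z)-3,7-dimethylocta-2,6-dien-1-ol | CC(C)=CCC/C(C)=C\CO | starting material
2 | neryl bromide, (2Z)-1-bromo-3,7-dimethylocta-2,6-diene | CC(C)=CCC/C(C)=C\CBr | intermediate
3 | 1-(trimethylsilyl)propyne | CC#C[Si](C)(C)C | starting material
4 | [3-(trimethylsilyl)prop-2-yn-1-yl]lithium | [Li]CC#C[Si](C)(C)C | intermediate
5 | trimethyl[(5Z)-6,10-dimethylundeca-5,9-dien-1-yn-1-yl]silane | CC(C)=CCC/C(C)=C\CCC#C[Si](C)(C)C | intermediate
6 | diisobutyl[(1Z,5Z)-6,10-dimethyl-1-(trimethylsilyl)undeca-1,5,9-trien-1-yl]alane | CC(C)=CCC/C(C)=C\CC/C=C(\[Si](C)(C)C)[Al](CC(C)C)CC(C)C | intermediate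
7 | trimethyl[(1Z,5Z)-6,10-dimethylundeca-1,5,9-trien-1-yl]silane | CC(C)=CCC/C(C)=C\CC/C=C\[Si](C)(C)C | intermediate
8 | (4aS,6S,8aR)-6-bromo-5,5,8a-trimethyl-3,4,4a,5,6,7,8,8a-octahydronaphthalene (cis-fused) | C1=C[C@@]2(C)CC[C@H](Br)C(C)(C)[C@H]2CC1 | intermediate
9 | secondary ozonide (1,2,4-trioxolane) of 8 across the former C8=C9 olefin | C1C[C@@H]2C(C)(C)[C@@H](Br)CC[C@]2(C)C3OOC1O3 | intermediate
10 | (1S,2S,4S)-4-bromo-1,3,3-trimethyl-2-(3-oxopropyl)cyclohexane-1-carbaldehyde | O=CCC[C@@H]1C(C)(C)[C@@H](Br)CC[C@]1(C)C=O | intermediate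
11 | (1S,2S,4S)-4-bromo-2-(but-3-yn-1-yl)-1,3,3-trimethylcyclohexane-1-carbaldehyde | C#CCC[C@@H]1C(C)(C)[C@@H](Br)CC[C@]1(C)C=O | intermediate
12 | 2-{(E)-2-[(1R,2S,4S)-4-bromo-2-(but-3-yn-1-yl)-1,3,3-trimethylcyclohexyl]ethenyl}-4,4,5,5-tetramethyl-1,3,2-dioxaborolane | C#CCC[C@@H]1C(C)(C)[C@@H](Br)CC[C@]1(C)/C=C/B1OC(C)(C)C(C)(C)O1 | intermediate
13 | 4-bromo-2,5-dimethoxybenzaldehyde | COc1cc(C=O)c(OC)cc1Br | starting material
14 | 4-bromo-2,5-dihydroxybenzaldehyde | Oc1cc(C=O)c(O)cc1Br | intermediate
15 | 4-bromo-2,5-bis[(triisopropylsilyl)oxy]benzaldehyde | O=Cc1cc(O[Si](C(C)C)(C(C)C)C(C)C)c(Br)cc1O[Si](C(C)C)(C(C)C)C(C)C | intermediate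
16 | 4-{(E)-2-[(1R,2S,4S)-4-bromo-2-(but-3-yn-1-yl)-1,3,3-trimethylcyclohexyl]ethenyl}-2,5-bis[(triisopropylsilyl)oxy]benzaldehyde | C#CCC[C@@H]1C(C)(C)[C@@H](Br)CC[C@]1(C)/C=C/c1cc(O[Si](C(C)C)(C(C)C)C(C)C)c(C=O)cc1O[Si](C(C)C)(C(C)C)C(C)C | intermediate
17 | 4-{[(1R,4aS,6S,8aR)-6-bromo-5,5,8a-trimethyl-2-methylidenedecahydronaphthalen-1-yl]methyl}-2,5-bis[(triisopropylsilyl)oxy]benzaldehyde | C=C1CC[C@@H]2C(C)(C)[C@@H](Br)CC[C@]2(C)[C@@H]1Cc1cc(O[Si](C(C)C)(C(C)C)C(C)C)c(C=O)cc1O[Si](C(C)C)(C(C)C)C(C)C | intermediate
18 | 4-{[(1R,4aS,6S,8aR)-6-bromo-5,5,8a-trimethyl-2-methylidenedecahydronaphthalen-1-yl]methyl}-2,5-dihydroxybenzaldehyde | C=C1CC[C@@H]2C(C)(C)[C@@H](Br)CC[C@]2(C)[C@@H]1Cc1cc(O)c(C=O)cc1O | target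

**Step count and risks**

Total step count: 12. Longest linear sequence: 10 steps (steps 1–7 and 10–12, from nerol); the arene branch has 2 steps (8 and 9).

Steps most likely to fail:

Step 4 (Proposed new method). The bromonium donor may attack the vinylsilane directly (bromodesilylation) instead of the terminal olefin. The C10 cation may lose a proton before the vinylsilane closes the second ring. Enantio-induction may erode because the catalyst class is established for arene terminators only.

The fallback uses known chemistry, sets out from 2 and comes back at 10. Neryl bromide 2 is coupled with 3-methoxybenzylmagnesium chloride (Li2CuCl4 cat., THF) to give 1-[(3Z)-4,8-dimethylnona-3,7-dien-1-yl]-3-methoxybenzene F1. The same catalytic enantioselective bromonium cyclization, now with an arene terminator, should give the cis-fused 2-bromo-7-methoxy-1,1,4a-trimethyl-1,2,3,4,4a,9,10,10a-octahydrophenanthrene F2. The anisole ring is degraded with RuCl3 (cat.)/NaIO4 to (1S,2S,4S)-4-bromo-2-(2-carboxyethyl)-1,3,3-trimethylcyclohexane-1-carboxylic acid F3. BH3·THF reduces both acids to (1S,2S,4S)-4-bromo-1-(hydroxymethyl)-2-(3-hydroxypropyl)-1,3,3-trimethylcyclohexane F4, and Swern oxidation returns dialdehyde 10.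

Step 11 (key step). Beta-hydride elimination of the benzylic palladium intermediate may outrun formate transfer and give a diene. Hydropalladation with reversed regiochemistry may end in simple semireduction of the alkyne. Facial discrimination in the carbopalladation next to the quaternary carbon may be insufficient.

The fallback sets out from 16 and comes back at 17. Iodoboration of the terminal alkyne with B-iodo-9-borabicyclo[3.3.1]nonane and protonolysis with acetic acid gives the 2-iodo-1-alkene 4-{(E)-2-[(1R,2S,4S)-4-bromo-2-(3-iodobut-3-en-1-yl)-1,3,3-trimethylcyclohexyl]ethenyl}-2,5-bis[(triisopropylsilyl)oxy]benzaldehyde F5. A vinyl radical generated from F5 with (Me3Si)3SiH and Et3B/air in toluene at low temperature closes ring B by 6-exo-trig addition to the styrene. The benzylic radical is reduced by the silane to give 17; the alkenyl iodide is abstracted much faster than the secondary alkyl bromide.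

Step 6. The 1,6-dialdehyde may undergo intramolecular aldol condensation under the basic conditions, and discrimination between the two formyl groups may be incomplete.

The fallback sets out from 10 and comes back at 12. The unhindered formyl group is converted selectively into its dimethyl acetal (HC(OMe)3, pyridinium p-toluenesulfonate, MeOH, 0 °C) to give (1S,2S,4S)-4-bromo-2-(3,3-dimethoxypropyl)-1,3,3-trimethylcyclohexane-1-carbaldehyde F6. The boron–Wittig olefination of step 7 is run on the remaining quaternary aldehyde to give 2-{(E)-2-[(1R,2S,4S)-4-bromo-2-(3,3-dimethoxypropyl)-1,3,3-trimethylcyclohexyl]ethenyl}-4,4,5,5-tetramethyl-1,3,2-dioxaborolane F7. Mild hydrolysis (pyridinium p-toluenesulfonate, acetone–water) liberates the aldehyde 3-{(1S,3S,6R)-3-bromo-2,2,6-trimethyl-6-[(E)-2-(4,4,5,5-tetramethyl-1,3,2-dioxaborolan-2-yl)ethenyl]cyclohexyl}propanal F8. The Ohira–Bestmann homologation, now with no second formyl group present, gives 12.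

Further compounds
F1 | step 4 | 1-[(3Z)-4,8-dimethylnona-3,7-dien-1-yl]-3-methoxybenzene | CC(C)=CCC/C(C)=C\CCc1cccc(OC)c1
F2 | step 4 | cis-fused 2-bromo-7-methoxy-1,1,4a-trimethyl-1,2,3,4,4a,9,10,10a-octahydrophenanthrene (ring A configuration as in 8) | C1C[C@@H]2C(C)(C)[C@@H](Br)CC[C@]2(C)c2ccc(OC)cc21
F3 | step 4 | (1S,2S,4S)-4-bromo-2-(2-carboxyethyl)-1,3,3-trimethylcyclohexane-1-carboxylic acid | OC(=O)CC[C@@H]1C(C)(C)[C@@H](Br)CC[C@]1(C)C(O)=O
F4 | step 4 | (1S,2S,4S)-4-bromo-1-(hydroxymethyl)-2-(3-hydroxypropyl)-1,3,3-trimethylcyclohexane | OCCC[C@@H]1C(C)(C)[C@@H](Br)CC[C@]1(C)CO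
F5 | step 11 | 4-{(E)-2-[(1R,2S,4S)-4-bromo-2-(3-iodobut-3-en-1-yl)-1,3,3-trimethylcyclohexyl]ethenyl}-2,5-bis[(triisopropylsilyl)oxy]benzaldehyde | C=C(I)CC[C@@H]1C(C)(C)[C@@H](Br)CC[C@]1(C)/C=C/c1cc(O[Si](C(C)C)(C(C)C)C(C)C)c(C=O)cc1O[Si](C(C)C)(C(C)C)C(C)C
F6 | step 6 | (1S,2S,4S)-4-bromo-2-(3,3-dimethoxypropyl)-1,3,3-trimethylcyclohexane-1-carbaldehyde | COC(OC)CC[C@@H]1C(C)(C)[C@@H](Br)CC[C@]1(C)C=O
F7 | step 6 | 2-{(E)-2-[(1R,2S,4S)-4-bromo-2-(3,3-dimethoxypropyl)-1,3,3-trimethylcyclohexyl]ethenyl}-4,4,5,5-tetramethyl-1,3,2-dioxaborolane | COC(OC)CC[C@@H]1C(C)(C)[C@@H](Br)CC[C@]1(C)/C=C/B1OC(C)(C)C(C)(C)O1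
F8 | step 6 | 3-{(1S,3S,6R)-3-bromo-2,2,6-trimethyl-6-[(E)-2-(4,4,5,5-tetramethyl-1,3,2-dioxaborolan-2-yl)ethenyl]cyclohexyl}propanal | O=CCC[C@@H]1C(C)(C)[C@@H](Br)CC[C@]1(C)/C=C/B1OC(C)(C)C(C)(C)O1
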